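**Plan**

- Retrosynthetic cuts, in order: C7–OAc (inverting esterification) ⇒ C7 carbinol/C8 configuration (C7 ketone, C8 left stereorandom) ⇒ C8–O(ring B) (phenoxide + racemic α-bromoketone of ring C) ⇒ C8'–O(ring A) (Mitsunobu) ⇒ ring B–C7' (aryl Grignard + (S)-propylene oxide).
- Forward: the chain is joined ring B → C8' carbinol → ring A ether → free ring B phenol → ring C ketone → carbinol → acetate; no ring is formed.
- Stereochemistry: C8' is bought as (S)-propylene oxide and inverted once to R. C7 and C8 are set together by one catalyst in a dynamic kinetic resolution (7R,8R, threo). C7 is then inverted to S in the step that installs the acetate (erythro).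
- Enabling feature: C8–H lies between the C7 aryl ketone (ring C side not enolizable) and the aryloxy oxygen of ring B, so C8 epimerizes under base and needs no control when the two halves are joined.

Key step: step 8

Assumption: the target is read as (7S,8R)-erythro at the acetoxy/aryloxy pair next to ring C (3,4,5-trimethoxyphenyl) and R at C8' of the ring B side chain (C7' = CH2, C8' = CH–O–ring A); ring A carries the E-propenyl group.

**Route**

Step 1
Reactants: 1 4-bromo-2,6-dimethoxyphenol
Product: 2 (4-bromo-2,6-dimethoxyphenoxy)(tert-butyl)dimethylsilane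
Conditions: TBSCl, imidazole, DMF, rt
Reagents that add atoms: tert-butyldimethylsilyl chloride, CC(C)(C)[Si](C)(C)Cl
Why: Imidazole-mediated silylation of the acidic phenol gives an aryl TBS ether that should survive Grignard formation, cuprate chemistry and the Mitsunobu reaction and can later be removed by fluoride without touching the propenyl group.

Step 2
Reactants: 2 (4-bromo-2,6-dimethoxyphenoxy)(tert-butyl)dimethylsilane; 3 (S)-propylene oxide
Product: 5 (2S)-1-[4-(tert-butyldimethylsilyloxy)-3,5-dimethoxyphenyl]propan-2-ol, via arylmagnesium bromide 4 (not isolated)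
Conditions: Mg, THF, 50 °C; then CuI (10 mol%), 3, −30 → 0 °C; H2O
Reagents that add atoms: none
Why: Copper-catalysed SN2 opening of the terminal epoxide by the aryl Grignard reagent at the unsubstituted CH2 forms the ring B–C7' bond and leaves the bought stereocentre untouched, so C8' is obtained as the (S)-carbinol.

Step 3
Reactants: 6 4-allyl-2,6-dimethoxyphenol
Product: 7 2,6-dimethoxy-4-[(E)-prop-1-en-1-yl]phenol
Conditions: RuClH(CO)(PPh3)3 (1 mol%), toluene, 80 °C
Reagents that add atoms: none
Why: Ruthenium hydride-catalysed olefin isomerization (insertion/β-hydride elimination) moves the double bond into conjugation with ring A, the E-styrene being the thermodynamic product and any minor Z isomer being removed at this early stage.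

Step 4
Reactants: 5 (2S)-1-[4-(tert-butyldimethylsilyloxy)-3,5-dimethoxyphenyl]propan-2-ol; 7 2,6-dimethoxy-4-[(E)-prop-1-en-1-yl]phenol
Product: 9 tert-butyl{4-[(2R)-2-{2,6-dimethoxy-4-[(E)-prop-1-en-1-yl]phenoxy}propyl]-2,6-dimethoxyphenoxy}dimethylsilane, via alkoxyphosphonium aryloxide 8 (not isolated)
Conditions: PPh3, DIAD (added last), THF, 0 °C → rt
Reagents that add atoms: none
Why: Mitsunobu etherification, in which the 2,6-dimethoxyphenol (pKa about 10) protonates the betaine and its phenoxide displaces the alkoxyphosphonium group by SN2, so the (S)-carbinol becomes the (R)-aryl ether at C8'.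

Step 5
Reactants: 9 tert-butyl{4-[(2R)-2-{2,6-dimethoxy-4-[(E)-prop-1-en-1-yl]phenoxy}propyl]-2,6-dimethoxyphenoxy}dimethylsilane
Product: 10 4-[(2R)-2-{2,6-dimethoxy-4-[(E)-prop-1-en-1-yl]phenoxy}propyl]-2,6-dimethoxyphenol
Conditions: TBAF (1.1 equiv), THF, 0 °C
Reagents that add atoms: none
Why: Fluoride-induced cleavage of the aryl O–Si bond frees the ring B phenol under conditions that leave the alkyl aryl ether, the C8' centre and the E-propenyl group untouched.

Step 6
Reactants: 11 1-(3,4,5-trimethoxyphenyl)propan-1-one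
Product: 12 (±)-2-bromo-1-(3,4,5-trimethoxyphenyl)propan-1-one
Conditions: CuBr2 (2 equiv), EtOAc/CHCl3, reflux
Reagents that add atoms: copper(II) bromide, Br[Cu]Br
Why: α-Bromination of an aryl ketone with CuBr2 proceeds through the enol at the only enolizable position (C8) and should spare the methoxylated ring.

Step 7
Reactants: 10 4-[(2R)-2-{2,6-dimethoxy-4-[(E)-prop-1-en-1-yl]phenoxy}propyl]-2,6-dimethoxyphenol; 12 (±)-2-bromo-1-(3,4,5-trimethoxyphenyl)propan-1-one
Product: 13 2-{4-[(2R)-2-{2,6-dimethoxy-4-[(E)-prop-1-en-1-yl]phenoxy}propyl]-2,6-dimethoxyphenoxy}-1-(3,4,5-trimethoxyphenyl)propan-1-one (both C8 epimers)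
Conditions: K2CO3, acetone, reflux
Reagents that add atoms: none
Why: Williamson-type SN2 displacement of the activated α-bromoketone by the potassium phenoxide forms the C8–O(ring B) bond and joins the two halves, the C8 configuration being left unset on purpose because the next step corrects it.

Step 8
Reactants: 13 2-{4-[(2R)-2-{2,6-dimethoxy-4-[(E)-prop-1-en-1-yl]phenoxy}propyl]-2,6-dimethoxyphenoxy}-1-(3,4,5-trimethoxyphenyl)propan-1-one (both C8 epimers)
Product: 16 (1R,2R)-2-{4-[(2R)-2-{2,6-dimethoxy-4-[(E)-prop-1-en-1-yl]phenoxy}propyl]-2,6-dimethoxyphenoxy}-1-(3,4,5-trimethoxyphenyl)propan-1-ol, via potassium enolate 14 (not isolated), via (8R)-ketone epimer 15 (not isolated)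
Conditions: trans-RuCl2[(R)-xylbinap][(R)-daipen] (1 mol%), KOtBu (0.3 equiv), H2 (10 atm), iPrOH/THF, 25 °C
Reagents that add atoms: none
Why: Noyori-type bifunctional hydrogenation: the Ru hydride delivers H− from Ru and H+ from N–H to the C7 carbonyl through an outer-sphere six-membered transition state, while KOtBu interconverts the two C8 epimers of 13 through enolate 14 faster than either is reduced, so all material should funnel through the faster-reacting epimer 15 (dynamic kinetic resolution). The closest known reaction type is the base-assisted DKR hydrogenation of configurationally labile α-alkoxy, α-aryloxy and α-amido ketones with diphosphine/diamine–Ru catalysts; no ring is closed. C7 is set by the catalyst: the (R)-XylBINAP/(R)-DAIPEN complex attacks the aryl ketone face that turns acetophenone into (S)-1-phenylethanol, which reads 7R here because C8 outranks ring C. C8 is set by the choice of epimer: in the polar Felkin–Anh arrangement the C8–O(ring B) bond lies anti to the incoming hydride with the methyl group inside, which pairs the 7R-directing catalyst with the 8R epimer and should give threo (7R,8R)-16, as in the threo-selective DKR reduction of benzoin-type α-oxygenated aryl ketones. The step needs epimerization faster than reduction, secured by the acidity of C8–H (α to the C7 ketone and bearing the aryloxy oxygen, ring C leaving no second enolizable site), and C=O over C=C chemoselectivity, which this catalyst class shows toward styrenes. The remote C8' centre is insulated by ring B, so catalyst control should be the same for both diastereomers of 13.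

Step 9
Reactants: 16 (1R,2R)-2-{4-[(2R)-2-{2,6-dimethoxy-4-[(E)-prop-1-en-1-yl]phenoxy}propyl]-2,6-dimethoxyphenoxy}-1-(3,4,5-trimethoxyphenyl)propan-1-ol
Product: 18 (1S,2R)-2-{4-[(2R)-2-{2,6-dimethoxy-4-[(E)-prop-1-en-1-yl]phenoxy}propyl]-2,6-dimethoxyphenoxy}-1-(3,4,5-trimethoxyphenyl)propyl acetate (target), via alkoxyphosphonium acetate 17 (not isolated)
Conditions: PPh3, DIAD, AcOH, toluene, 0 °C → rt
Reagents that add atoms: acetic acid, CC(=O)O
Why: Mitsunobu esterification, in which acetate displaces the C7 alkoxyphosphonium group by SN2 with inversion, should turn the threo (7R)-alcohol into the erythro (7S)-acetate in the same operation that installs the ester, SN1 leakage being disfavoured because the flanking 3,5-methoxy groups twist the 4-methoxy group out of conjugation with C7.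

**Compound list**

1 | 4-bromo-2,6-dimethoxyphenol | COc1cc(Br)cc(OC)c1O | starting material
2 | (4-bromo-2,6-dimethoxyphenoxy)(tert-butyl)dimethylsilane | COc1cc(Br)cc(OC)c1O[Si](C)(C)C(C)(C)C | intermediate
3 | (S)-propylene oxide, (2S)-2-methyloxirane | C[C@H]1CO1 | starting material
4 | [4-(tert-butyldimethylsilyloxy)-3,5-dimethoxyphenyl]magnesium bromide | COc1cc([Mg]Br)cc(OC)c1O[Si](C)(C)C(C)(C)C | intermediate
5 | (2S)-1-[4-(tert-butyldimethylsilyloxy)-3,5-dimethoxyphenyl]propan-2-ol | C[C@H](O)Cc1cc(OC)c(O[Si](C)(C)C(C)(C)C)c(OC)c1 | intermediate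
6 | 4-allyl-2,6-dimethoxyphenol | C=CCc1cc(OC)c(O)c(OC)c1 | starting material
7 | 2,6-dimethoxy-4-[(E)-prop-1-en-1-yl]phenol | C/C=C/c1cc(OC)c(O)c(OC)c1 | intermediate
8 | (2S)-alkoxytriphenylphosphonium ion of 5 paired with the phenoxide of 7 | C[C@H](O[P+](c1ccccc1)(c1ccccc1)c1ccccc1)Cc1cc(OC)c(O[Si](C)(C)C(C)(C)C)c(OC)c1.C/C=C/c1cc(OC)c([O-])c(OC)c1 | intermediate
9 | tert-butyl{4-[(2R)-2-{2,6-dimethoxy-4-[(E)-prop-1-en-1-yl]phenoxy}propyl]-2,6-dimethoxyphenoxy}dimethylsilane | C/C=C/c1cc(OC)c(O[C@H](C)Cc2cc(OC)c(O[Si](C)(C)C(C)(C)C)c(OC)c2)c(OC)c1 | intermediate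
10 | 4-[(2R)-2-{2,6-dimethoxy-4-[(E)-prop-1-en-1-yl]phenoxy}propyl]-2,6-dimethoxyphenol | C/C=C/c1cc(OC)c(O[C@H](C)Cc2cc(OC)c(O)c(OC)c2)c(OC)c1 | intermediate
11 | 1-(3,4,5-trimethoxyphenyl)propan-1-one | CCC(=O)c1cc(OC)c(OC)c(OC)c1 | starting material
12 | (±)-2-bromo-1-(3,4,5-trimethoxyphenyl)propan-1-one | CC(Br)C(=O)c1cc(OC)c(OC)c(OC)c1 | intermediate
13 | 2-{4-[(2R)-2-{2,6-dimethoxy-4-[(E)-prop-1-en-1-yl]phenoxy}propyl]-2,6-dimethoxyphenoxy}-1-(3,4,5-trimethoxyphenyl)propan-1-one, mixture of C8 epimers | C/C=C/c1cc(OC)c(O[C@H](C)Cc2cc(OC)c(OC(C)C(=O)c3cc(OC)c(OC)c(OC)c3)c(OC)c2)c(OC)c1 | intermediate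
14 | potassium enolate of ketone 13 (C7–C8 enolate) | C/C=C/c1cc(OC)c(O[C@H](C)Cc2cc(OC)c(OC(C)=C([O-])c3cc(OC)c(OC)c(OC)c3)c(OC)c2)c(OC)c1.[K+] | intermediate
15 | (2R)-2-{4-[(2R)-2-{2,6-dimethoxy-4-[(E)-prop-1-en-1-yl]phenoxy}propyl]-2,6-dimethoxyphenoxy}-1-(3,4,5-trimethoxyphenyl)propan-1-one, the (8R) epimer of 13 | C/C=C/c1cc(OC)c(O[C@H](C)Cc2cc(OC)c(O[C@H](C)C(=O)c3cc(OC)c(OC)c(OC)c3)c(OC)c2)c(OC)c1 | intermediate
16 | (1R,2R)-2-{4-[(2R)-2-{2,6-dimethoxy-4-[(E)-prop-1-en-1-yl]phenoxy}propyl]-2,6-dimethoxyphenoxy}-1-(3,4,5-trimethoxyphenyl)propan-1-ol | C/C=C/c1cc(OC)c(O[C@H](C)Cc2cc(OC)c(O[C@H](C)[C@H](O)c3cc(OC)c(OC)c(OC)c3)c(OC)c2)c(OC)c1 | intermediate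
17 | C7 alkoxytriphenylphosphonium acetate derived from 16 | C/C=C/c1cc(OC)c(O[C@H](C)Cc2cc(OC)c(O[C@H](C)[C@H](O[P+](c3ccccc3)(c3ccccc3)c3ccccc3)c3cc(OC)c(OC)c(OC)c3)c(OC)c2)c(OC)c1.CC(=O)[O-] | intermediate
18 | (1S,2R)-2-{4-[(2R)-2-{2,6-dimethoxy-4-[(E)-prop-1-en-1-yl]phenoxy}propyl]-2,6-dimethoxyphenoxy}-1-(3,4,5-trimethoxyphenyl)propyl acetate | C/C=C/c1cc(OC)c(O[C@H](C)Cc2cc(OC)c(O[C@H](C)[C@@H](OC(C)=O)c3cc(OC)c(OC)c(OC)c3)c(OC)c2)c(OC)c1 | target

**Step count and risks**

Total step count: 9. Longest linear sequence: 7 steps (steps 1, 2, 4, 5, 7, 8, 9); steps 3 and 6 are single-step side branches.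

Steps most likely to fail:

1. Step 8. Epimerization at C8 may be slower than hydrogenation, so that a plain kinetic resolution gives a mixture of diastereomers, or the faster-reacting epimer may not be the one the Felkin–Anh argument predicts. The fallback sets out from 10 and comes back at 16, with C8 taken from the chiral pool instead of from the catalyst. Mitsunobu reaction of 10 with ethyl (S)-lactate (PPh3, DIAD) should give, with inversion, ethyl (2R)-2-{4-[(2R)-2-{2,6-dimethoxy-4-[(E)-prop-1-en-1-yl]phenoxy}propyl]-2,6-dimethoxyphenoxy}propanoate F1. MeNH(OMe)·HCl/iPrMgCl should convert it into the Weinreb amide (2R)-N-methoxy-N-methyl-2-{4-[(2R)-2-{2,6-dimethoxy-4-[(E)-prop-1-en-1-yl]phenoxy}propyl]-2,6-dimethoxyphenoxy}propanamide F2. Commercial 3,4,5-trimethoxyphenylmagnesium bromide should then give ketone 15 as the single (8R) epimer. Reduction with a bulky non-chelating hydride (L-Selectride, THF, −78 °C, Felkin–Anh control by the substrate) should lead to threo 16.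

2. Step 9. The activated benzylic C7–O bond may ionize, which would cost the clean inversion, or E2 elimination toward the enol ether may compete at the hindered centre. The fallback sets out from 16 and comes back at 18, inverting C7 by oxidation and chelation-controlled reduction instead of by SN2. Buffered Dess–Martin oxidation of 16 should give 15 without touching C8. Zn(BH4)2 (Et2O, −20 °C) should reduce 15 through the zinc chelate between C7=O and the C8 aryloxy oxygen to the erythro alcohol (1S,2R)-2-{4-[(2R)-2-{2,6-dimethoxy-4-[(E)-prop-1-en-1-yl]phenoxy}propyl]-2,6-dimethoxyphenoxy}-1-(3,4,5-trimethoxyphenyl)propan-1-ol F3. Ac2O/pyridine/DMAP should then give 18 with retention.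

3. Step 4. E2 elimination of the activated homobenzylic carbinol to a conjugated propenylarene may outrun SN2 attack by the hindered phenoxide. The fallback sets out from 7 and comes back at 9, taking C8' from lactate and forming the C7'–ring B bond last. Mitsunobu reaction of 7 with ethyl (S)-lactate should give ethyl (2R)-2-{2,6-dimethoxy-4-[(E)-prop-1-en-1-yl]phenoxy}propanoate F4, an SN2 reaction at an ester-activated carbinol that cannot eliminate to a styrene. LiAlH4 should reduce it to (2R)-2-{2,6-dimethoxy-4-[(E)-prop-1-en-1-yl]phenoxy}propan-1-ol F5. TsCl/pyridine should give (2R)-2-{2,6-dimethoxy-4-[(E)-prop-1-en-1-yl]phenoxy}propyl 4-methylbenzenesulfonate F6. Copper-catalysed coupling (Li2CuCl4, THF, −30 °C → rt) of F6 with the Grignard reagent 4 from step 2 should give 9 with the stereocentre untouched.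

**Further compounds**

F1 | step 8 | ethyl (2R)-2-{4-[(2R)-2-{2,6-dimethoxy-4-[(E)-prop-1-en-1-yl]phenoxy}propyl]-2,6-dimethoxyphenoxy}propanoate | C/C=C/c1cc(OC)c(O[C@H](C)Cc2cc(OC)c(O[C@H](C)C(=O)OCC)c(OC)c2)c(OC)c1
F2 | step 8 | (2R)-N-methoxy-N-methyl-2-{4-[(2R)-2-{2,6-dimethoxy-4-[(E)-prop-1-en-1-yl]phenoxy}propyl]-2,6-dimethoxyphenoxy}propanamide | C/C=C/c1cc(OC)c(O[C@H](C)Cc2cc(OC)c(O[C@H](C)C(=O)N(C)OC)c(OC)c2)c(OC)c1
F3 | step 9 | (1S,2R)-2-{4-[(2R)-2-{2,6-dimethoxy-4-[(E)-prop-1-en-1-yl]phenoxy}propyl]-2,6-dimethoxyphenoxy}-1-(3,4,5-trimethoxyphenyl)propan-1-ol | C/C=C/c1cc(OC)c(O[C@H](C)Cc2cc(OC)c(O[C@H](C)[C@@H](O)c3cc(OC)c(OC)c(OC)c3)c(OC)c2)c(OC)c1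
F4 | step 4 | ethyl (2R)-2-{2,6-dimethoxy-4-[(E)-prop-1-en-1-yl]phenoxy}propanoate | C/C=C/c1cc(OC)c(O[C@H](C)C(=O)OCC)c(OC)c1
F5 | step 4 | (2R)-2-{2,6-dimethoxy-4-[(E)-prop-1-en-1-yl]phenoxy}propan-1-ol | C/C=C/c1cc(OC)c(O[C@H](C)CO)c(OC)c1
F6 | step 4 | (2R)-2-{2,6-dimethoxy-4-[(E)-prop-1-en-1-yl]phenoxy}propyl 4-methylbenzenesulfonate | C/C=C/c1cc(OC)c(O[C@H](C)COS(=O)(=O)c2ccc(C)cc2)c(OC)c1
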